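The lactone bond C4–C5 is made first as a bond of a temporary oxane. Locants: lactone O1, C2–C6; side chain C1′–C15′. Because C4 is the β-carbon of the enoate and C6–O1 and C2′–OH are 1,3-anti, an (E)-β-alkoxyacrylate hung on O2′ of a C2′ homoallylic alcohol undergoes Prins cyclisation: one operation forms C4–C5, closes the oxane O2′–C4–C5–C6–C1′–C2′ and sets the C6 oxygen all-cis, i.e. anti to C2′. Retro-oxa-Michael opening then returns O2′ as the free hydroxyl and C3=C4; photoisomerisation lactonises onto O at C6. The precursor is built by three reagent-controlled allylborations from decanal.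

Key step: step 9

Remark on the chemistry: both enantiomers of B-allyldiisopinocampheylborane are assumed to be used as their commercial pentane solutions; TIPS = triisopropylsilyl.

Step 1
Reactants: 1 decanal
Product: 3 (4S)-tridec-1-en-4-ol, via borinate 2 (not isolated)
Conditions: (+)-Ipc2B(allyl) (from (−)-α-pinene), Et2O, −78 °C; then NaOH, H2O2, H2O, 0 °C → rt
Reagents that add atoms: (+)-B-allyldiisopinocampheylborane C=CCB([C@H]1C[C@H]2C[C@@H]([C@@H]1C)C2(C)C)[C@H]1C[C@H]2C[C@@H]([C@@H]1C)C2(C)C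
Why: Brown asymmetric allylboration through a closed chair (Zimmerman–Traxler) transition state, in which the (−)-α-pinene-derived reagent attacks the Re face of the aldehyde and so sets C6′ as S under reagent control.

Step 2
Reactants: 3 (4S)-tridec-1-en-4-ol
Product: 4 (4S)-4-(TIPS-oxy)tridec-1-ene
Conditions: TIPSOTf, 2,6-lutidine, CH2Cl2, 0 °C
Reagents that add atoms: triisopropylsilyl triflate CC(C)[Si](C(C)C)(C(C)C)OS(=O)(=O)C(F)(F)F
Why: Silyl ether formation with a silyl triflate and a hindered base, the triisopropylsilyl group being chosen because it should survive the later trifluoroacetic acid and amide-base steps.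

Step 3
Reactants: 4 (4S)-4-(TIPS-oxy)tridec-1-ene
Product: 6 (3S)-3-(TIPS-oxy)dodecanal, via ozonide 5 (not isolated)
Conditions: O3, CH2Cl2, −78 °C; then PPh3, −78 °C → rt
Reagents that add atoms: ozone [O-][O+]=O
Why: Ozonolysis with reductive phosphine work-up cleaves the terminal alkene to the β-silyloxy aldehyde without touching the stereocenter.

Step 4
Reactants: 6 (3S)-3-(TIPS-oxy)dodecanal
Product: 8 (4S,6S)-6-(TIPS-oxy)pentadec-1-en-4-ol, via borinate 7 (not isolated)
Conditions: (−)-Ipc2B(allyl) (from (+)-α-pinene), Et2O, −78 °C; then NaOH, H2O2, H2O, 0 °C → rt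
Reagents that add atoms: (−)-B-allyldiisopinocampheylborane C=CCB([C@@H]1C[C@@H]2C[C@H]([C@H]1C)C2(C)C)[C@@H]1C[C@@H]2C[C@H]([C@H]1C)C2(C)C
Why: Brown allylboration under reagent control, in which the (+)-α-pinene-derived reagent attacks the Si face and sets C4′ anti to C6′, overriding the small intrinsic bias of the β-silyloxy aldehyde.

Step 5
Reactants: 8 (4S,6S)-6-(TIPS-oxy)pentadec-1-en-4-ol
Product: 9 (4S,6S)-4,6-bis(TIPS-oxy)pentadec-1-ene
Conditions: TIPSOTf, 2,6-lutidine, CH2Cl2, 0 °C → rt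
Reagents that add atoms: triisopropylsilyl triflate CC(C)[Si](C(C)C)(C(C)C)OS(=O)(=O)C(F)(F)F
Why: Silyl ether formation, for which the reactive triflate should silylate even this more hindered secondary alcohol.

Step 6
Reactants: 9 (4S,6S)-4,6-bis(TIPS-oxy)pentadec-1-ene
Product: 11 (3R,5S)-3,5-bis(TIPS-oxy)tetradecanal, via ozonide 10 (not isolated)
Conditions: O3, CH2Cl2, −78 °C; then PPh3, −78 °C → rt
Reagents that add atoms: ozone [O-][O+]=O
Why: Ozonolysis with reductive work-up, as in step 3, leaves both stereocenters untouched.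

Step 7
Reactants: 11 (3R,5S)-3,5-bis(TIPS-oxy)tetradecanal
Product: 13 (4R,6S,8S)-6,8-bis(TIPS-oxy)heptadec-1-en-4-ol, via borinate 12 (not isolated)
Conditions: (+)-Ipc2B(allyl) (from (−)-α-pinene), Et2O, −78 °C; then NaOH, H2O2, H2O, 0 °C → rt
Reagents that add atoms: (+)-B-allyldiisopinocampheylborane C=CCB([C@H]1C[C@H]2C[C@@H]([C@@H]1C)C2(C)C)[C@H]1C[C@H]2C[C@@H]([C@@H]1C)C2(C)C
Why: Brown allylboration under reagent control, Re-face attack setting C2′ anti to C4′ and delivering the allyl group that carries C1′, C6 and C5.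

Step 8
Reactants: 13 (4R,6S,8S)-6,8-bis(TIPS-oxy)heptadec-1-en-4-ol; 14 methyl propiolate
Product: 15 methyl (2E)-3-{[(4R,6S,8S)-6,8-bis(TIPS-oxy)heptadec-1-en-4-yl]oxy}prop-2-enoate
Conditions: N-methylmorpholine, CH2Cl2, rt
Reagents that add atoms: none
Why: Amine-catalysed oxa-Michael addition of the secondary alcohol to the propiolate should give the (E)-β-alkoxyacrylate (vinylogous carbonate) selectively, with no new stereocenter.

Step 9
Reactants: 15 methyl (2E)-3-{[(4R,6S,8S)-6,8-bis(TIPS-oxy)heptadec-1-en-4-yl]oxy}prop-2-enoate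
Product: 17 methyl 2-[(2S,4R,6R)-6-[(2S,4S)-2,4-bis(TIPS-oxy)tridecyl]-4-hydroxyoxan-2-yl]acetate, via trifluoroacetate 16 (not isolated)
Conditions: CF3CO2H (excess), CH2Cl2, 0 °C → rt; evaporate; then K2CO3, MeOH, rt
Reagents that add atoms: trifluoroacetic acid OC(=O)C(F)(F)F
Why: Trifluoroacetic acid protonates C3 of the (E)-β-alkoxyacrylate to give an oxocarbenium ion at C4 on O2′, the terminal alkene carbon C5 attacks C4 through a chair transition state to form the C4–C5 bond, the resulting secondary C6 cation is captured by trifluoroacetate, and methanolysis of that ester in the same flask frees the C6 hydroxyl. The closest known reaction type is the acid-promoted Prins cyclisation of homoallylic β-alkoxyacrylates to 2,6-cis-4-hydroxyoxanes. The oxane O2′–C4–C5–C6–C1′–C2′ closes in a 6-endo-trig mode of the alkene onto the oxocarbenium carbon. C4 is set by the chair in which the CH2CO2Me group of the (E)-oxocarbenium ion and the C2′ side chain are both equatorial (2,6-cis; this center is erased again in step 10), and C6 is set by equatorial capture of the cation, which places its oxygen cis to both ring substituents, i.e. 1,3-anti to O2′ in the open chain, as the target requires. The step needs cyclisation to outrun 2-oxonia-Cope exchange and silyl ether acidolysis, which the highly electrophilic ester-bearing oxocarbenium ion, the all-equatorial chair and the acid-stable triisopropylsilyl ethers should secure.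

Step 10
Reactants: 17 methyl 2-[(2S,4R,6R)-6-[(2S,4S)-2,4-bis(TIPS-oxy)tridecyl]-4-hydroxyoxan-2-yl]acetate
Product: 18 methyl (2E,5S,7R,9S,11S)-5,7-dihydroxy-9,11-bis(TIPS-oxy)icos-2-enoate
Conditions: LiN(SiMe3)2 (2.5 equiv), THF, −78 → −10 °C; then AcOH, −78 °C
Reagents that add atoms: none
Why: Retro-oxa-Michael (E1cB) fragmentation, in which the ester enolate expels the ring oxygen (downhill because an enolate is exchanged for an alkoxide) to give the (E)-enoate with the C2′ hydroxyl restored, the C4 stereocenter disappearing and C6, C2′, C4′ and C6′ staying untouched.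

Step 11
Reactants: 18 methyl (2E,5S,7R,9S,11S)-5,7-dihydroxy-9,11-bis(TIPS-oxy)icos-2-enoate
Product: 20 (6S)-6-[(2R,4S,6S)-2-hydroxy-4,6-bis(TIPS-oxy)pentadecyl]-5,6-dihydro-2H-pyran-2-one, via (Z)-enoate 19 (not isolated)
Conditions: hν (254 nm, quartz), camphorsulfonic acid (cat.), MeCN (dilute, degassed), rt
Reagents that add atoms: none
Why: Photochemical E→Z isomerisation of the enoate with acid-catalysed lactonisation of the Z isomer by the C6 hydroxyl draining the photoequilibrium (photoisomerisation–lactonisation), the C2′ hydroxyl being unable to close a six-membered lactone.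

Step 12
Reactants: 20 (6S)-6-[(2R,4S,6S)-2-hydroxy-4,6-bis(TIPS-oxy)pentadecyl]-5,6-dihydro-2H-pyran-2-one
Product: 21 (6S)-6-[(2S,4R,6S)-2,4,6-trihydroxypentadecyl]-5,6-dihydro-2H-pyran-2-one
Conditions: HF·pyridine, pyridine, THF, 0 °C → rt
Reagents that add atoms: none
Why: Fluoride-mediated cleavage of both silyl ethers under buffered acidic conditions that should leave the unsaturated lactone and its anti-configured 2′-hydroxyl intact.

Compound list
1 | decanal | CCCCCCCCCC=O | starting material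
2 | (4S)-tridec-1-en-4-yl bis[(1S,2R,3S,5S)-isopinocampheyl]borinate | CCCCCCCCC[C@H](OB([C@H]1C[C@H]2C[C@@H]([C@@H]1C)C2(C)C)[C@H]1C[C@H]2C[C@@H]([C@@H]1C)C2(C)C)CC=C | intermediate
3 | (4S)-tridec-1-en-4-ol | CCCCCCCCC[C@H](O)CC=C | intermediate
4 | (4S)-4-(triisopropylsilyloxy)tridec-1-ene | CCCCCCCCC[C@H](O[Si](C(C)C)(C(C)C)C(C)C)CC=C | intermediate
5 | 3-[(2S)-2-(triisopropylsilyloxy)undecyl]-1,2,4-trioxolane (secondary ozonide of 4, both epimers at the trioxolane carbon) | CCCCCCCCC[C@H](O[Si](C(C)C)(C(C)C)C(C)C)CC1OCOO1 | intermediate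
6 | (3S)-3-(triisopropylsilyloxy)dodecanal | CCCCCCCCC[C@H](O[Si](C(C)C)(C(C)C)C(C)C)CC=O | intermediate
7 | (4S,6S)-6-(triisopropylsilyloxy)pentadec-1-en-4-yl bis[(1R,2S,3R,5R)-isopinocampheyl]borinate | CCCCCCCCC[C@H](O[Si](C(C)C)(C(C)C)C(C)C)C[C@@H](OB([C@@H]1C[C@@H]2C[C@H]([C@H]1C)C2(C)C)[C@@H]1C[C@@H]2C[C@H]([C@H]1C)C2(C)C)CC=C | intermediate
8 | (4S,6S)-6-(triisopropylsilyloxy)pentadec-1-en-4-ol | CCCCCCCCC[C@H](O[Si](C(C)C)(C(C)C)C(C)C)C[C@@H](O)CC=C | intermediate
9 | (4S,6S)-4,6-bis(triisopropylsilyloxy)pentadec-1-ene | CCCCCCCCC[C@H](O[Si](C(C)C)(C(C)C)C(C)C)C[C@@H](O[Si](C(C)C)(C(C)C)C(C)C)CC=C | intermediate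
10 | 3-[(2R,4S)-2,4-bis(triisopropylsilyloxy)tridecyl]-1,2,4-trioxolane (secondary ozonide of 9, both epimers at the trioxolane carbon) | CCCCCCCCC[C@H](O[Si](C(C)C)(C(C)C)C(C)C)C[C@@H](O[Si](C(C)C)(C(C)C)C(C)C)CC1OCOO1 | intermediate
11 | (3R,5S)-3,5-bis(triisopropylsilyloxy)tetradecanal | CCCCCCCCC[C@H](O[Si](C(C)C)(C(C)C)C(C)C)C[C@@H](O[Si](C(C)C)(C(C)C)C(C)C)CC=O | intermediate
12 | (4R,6S,8S)-6,8-bis(triisopropylsilyloxy)heptadec-1-en-4-yl bis[(1S,2R,3S,5S)-isopinocampheyl]borinate | CCCCCCCCC[C@H](O[Si](C(C)C)(C(C)C)C(C)C)C[C@@H](O[Si](C(C)C)(C(C)C)C(C)C)C[C@H](OB([C@H]1C[C@H]2C[C@@H]([C@@H]1C)C2(C)C)[C@H]1C[C@H]2C[C@@H]([C@@H]1C)C2(C)C)CC=C | intermediate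
13 | (4R,6S,8S)-6,8-bis(triisopropylsilyloxy)heptadec-1-en-4-ol | CCCCCCCCC[C@H](O[Si](C(C)C)(C(C)C)C(C)C)C[C@@H](O[Si](C(C)C)(C(C)C)C(C)C)C[C@H](O)CC=C | intermediate
14 | methyl propiolate | C#CC(=O)OC | starting material
15 | methyl (2E)-3-{[(4R,6S,8S)-6,8-bis(triisopropylsilyloxy)heptadec-1-en-4-yl]oxy}prop-2-enoate | CCCCCCCCC[C@H](O[Si](C(C)C)(C(C)C)C(C)C)C[C@@H](O[Si](C(C)C)(C(C)C)C(C)C)C[C@H](O/C=C/C(=O)OC)CC=C | intermediate
16 | methyl 2-[(2S,4R,6R)-6-[(2S,4S)-2,4-bis(triisopropylsilyloxy)tridecyl]-4-(trifluoroacetoxy)oxan-2-yl]acetate (all-cis oxane) | CCCCCCCCC[C@H](O[Si](C(C)C)(C(C)C)C(C)C)C[C@@H](O[Si](C(C)C)(C(C)C)C(C)C)C[C@H](O1)C[C@@H](OC(=O)C(F)(F)F)C[C@H]1CC(=O)OC | intermediate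
17 | methyl 2-[(2S,4R,6R)-6-[(2S,4S)-2,4-bis(triisopropylsilyloxy)tridecyl]-4-hydroxyoxan-2-yl]acetate (all-cis oxane, three equatorial substituents) | CCCCCCCCC[C@H](O[Si](C(C)C)(C(C)C)C(C)C)C[C@@H](O[Si](C(C)C)(C(C)C)C(C)C)C[C@H](O1)C[C@@H](O)C[C@H]1CC(=O)OC | intermediate
18 | methyl (2E,5S,7R,9S,11S)-5,7-dihydroxy-9,11-bis(triisopropylsilyloxy)icos-2-enoate | CCCCCCCCC[C@H](O[Si](C(C)C)(C(C)C)C(C)C)C[C@@H](O[Si](C(C)C)(C(C)C)C(C)C)C[C@H](O)C[C@@H](O)C/C=C/C(=O)OC | intermediate
19 | methyl (2Z,5S,7R,9S,11S)-5,7-dihydroxy-9,11-bis(triisopropylsilyloxy)icos-2-enoate | CCCCCCCCC[C@H](O[Si](C(C)C)(C(C)C)C(C)C)C[C@@H](O[Si](C(C)C)(C(C)C)C(C)C)C[C@H](O)C[C@@H](O)C/C=C\C(=O)OC | intermediate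
20 | (6S)-6-[(2R,4S,6S)-2-hydroxy-4,6-bis(triisopropylsilyloxy)pentadecyl]-5,6-dihydro-2H-pyran-2-one | CCCCCCCCC[C@H](O[Si](C(C)C)(C(C)C)C(C)C)C[C@@H](O[Si](C(C)C)(C(C)C)C(C)C)C[C@H](O)C[C@@H]1CC=CC(=O)O1 | intermediate
21 | (6S)-6-[(2S,4R,6S)-2,4,6-trihydroxypentadecyl]-5,6-dihydro-2H-pyran-2-one | CCCCCCCCC[C@H](O)C[C@@H](O)C[C@H](O)C[C@@H]1CC=CC(=O)O1 | target

Total step count: 12
Longest linear sequence: 12 steps (1 → 21)

Steps most likely to fail

Step 11. The E→Z photoisomerisation may stay incomplete, the Z ester may lactonise slowly, and light-induced deconjugation or [2+2] dimerisation may compete. The fallback is thermal and needs no light. Setting out from 18, the methyl ester is saponified (LiOH, THF–H2O, 0 °C) to (2E,5S,7R,9S,11S)-5,7-dihydroxy-9,11-bis(triisopropylsilyloxy)icos-2-enoic acid F1. F1 is then treated with 2,4,6-trichlorobenzoyl chloride in pyridine at high dilution (rt). The mixed anhydride adds pyridine reversibly at C4, which equilibrates the C3=C4 geometry, and only the Z form can be closed by the C6 hydroxyl. The fallback comes back to the route at 20.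

Step 9. Acid-induced loss of a silyl ether, 2-oxonia-Cope exchange that erodes the C2′ configuration, or unselective capture or elimination of the C6 cation may occur. The fallback closes the same C4–C5 bond by a radical instead of a cation. Setting out from 15, the terminal alkene is epoxidised (mCPBA, NaHCO3, CH2Cl2; the electron-poor alkoxyacrylate should be left alone) to the terminal epoxide F2 as both epimers at the oxirane carbon. Hydrolytic kinetic resolution (H2O 0.55 equiv, THF) uses the enantiomer of (salen)Co(OAc) (trivalent cobalt) that hydrolyses the unwanted epimer. It retains the epoxide with R configuration at the oxirane CH F3, while the other epimer is hydrolysed to the 1,2-diol F4 and removed by chromatography. LiI, AcOH in THF opens F3 at C5 to the iodohydrin F5. Bu3SnH, AIBN in benzene at 80 °C then generates the C5 radical, which adds 6-exo-trig to C4 of the alkoxyacrylate through a chair with all substituents equatorial. This should give the 2,6-cis oxane directly, and the fallback comes back to the route at 17.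

Step 10. Re-addition of the liberated C2′ alkoxide to the enoate on warming or quench (return to the oxane or its 2,6-trans epimer), oxygen-to-oxygen silyl migration, or γ-deprotonation of the product by excess base may occur. The fallback is a Lewis-acid fragmentation with silyl trapping in place of a free alkoxide. Setting out from 17, TMSOTf and Et3N (CH2Cl2, 0 °C → rt) silylate the C6 hydroxyl, convert the ester into its ketene silyl acetal and silylate the ring oxygen. Departure of the ring oxygen as a silyl ether makes the β-elimination irreversible and gives the bis(trimethylsilyl) ether of the (E)-enoate F6. Citric acid in MeOH removes the two trimethylsilyl groups selectively, and the fallback comes back to the route at 18.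

Further compounds
F1 | step 11 | (2E,5S,7R,9S,11S)-5,7-dihydroxy-9,11-bis(triisopropylsilyloxy)icos-2-enoic acid | CCCCCCCCC[C@H](O[Si](C(C)C)(C(C)C)C(C)C)C[C@@H](O[Si](C(C)C)(C(C)C)C(C)C)C[C@H](O)C[C@@H](O)C/C=C/C(=O)O
F2 | step 9 | terminal epoxide of 15 (methyl (2E)-3-alkoxyacrylate retained, both epimers at the oxirane CH) | CCCCCCCCC[C@H](O[Si](C(C)C)(C(C)C)C(C)C)C[C@@H](O[Si](C(C)C)(C(C)C)C(C)C)C[C@H](O/C=C/C(=O)OC)CC1CO1
F3 | step 9 | terminal epoxide of 15 with R configuration at the oxirane CH | CCCCCCCCC[C@H](O[Si](C(C)C)(C(C)C)C(C)C)C[C@@H](O[Si](C(C)C)(C(C)C)C(C)C)C[C@H](O/C=C/C(=O)OC)C[C@@H]1CO1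
F4 | step 9 | 1,2-diol from hydrolysis of the unwanted epoxide epimer (S at the secondary carbinol) | CCCCCCCCC[C@H](O[Si](C(C)C)(C(C)C)C(C)C)C[C@@H](O[Si](C(C)C)(C(C)C)C(C)C)C[C@H](O/C=C/C(=O)OC)C[C@H](O)CO
F5 | step 9 | iodohydrin from F3 (primary iodide at C5, R-configured secondary alcohol at C6) | CCCCCCCCC[C@H](O[Si](C(C)C)(C(C)C)C(C)C)C[C@@H](O[Si](C(C)C)(C(C)C)C(C)C)C[C@H](O/C=C/C(=O)OC)C[C@@H](O)CI
F6 | step 10 | methyl (2E,5S,7R,9R,11S)-5,7-bis(trimethylsilyloxy)-9,11-bis(triisopropylsilyloxy)icos-2-enoate | CCCCCCCCC[C@H](O[Si](C(C)C)(C(C)C)C(C)C)C[C@@H](O[Si](C(C)C)(C(C)C)C(C)C)C[C@H](O[Si](C)(C)C)C[C@@H](O[Si](C)(C)C)C/C=C/C(=O)OC
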